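**Retrosynthetic overview**
1. Labels: C1 = ketone carbon, C2 = ring carbon bearing the CH2O carbon C7, C3 = vinylic CH, C4 = CH–O-tigloyl, C5 = CH–isopropyl, C6 = CH–OH; the target is (4S,5R,6R), with O4 cis and O6 trans to the isopropyl group.
2. Ester C–O bonds last (O4 and O7 acylated while O6 is silylated); C2–C7 by Morita–Baylis–Hillman hydroxymethylation of the enone.
3. Key disconnection C1–C6: a two-carbon acetyl anion equivalent (reversed polarity at C1) adds to a C6 aldehyde under Felkin/1,3-anti control and sets C6; its enol ether carbon C2 is kept as a latent nucleophile.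
4. Ring formation (one ring, the cyclohexenone): C2–C3 closure of that enol ether onto a C3 acetal, then loss of methanol, so the ring is a union of a 1,2-dinucleophile with a 1,4-dielectrophile.
5. C4–C5 and both their configurations come from one amine-catalysed anti cross-aldol of two simple aldehydes.

Assumption: both acyl groups are read from the SMILES as (E)-2-methylbut-2-enoyl (tigloyl); numbers go to every compound that supplies atoms of the target and to every intermediate, while silylating agents, acids, bases and catalysts are named in the Conditions lines.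

Step 1
Reactants: 1 3-methylbutanal; 2 2,2-dimethoxyacetaldehyde
Product: 3 (2S,3R)-3-hydroxy-4,4-dimethoxy-2-(propan-2-yl)butanal
Conditions: L-proline (20 mol%), DMF, 4 °C; 1 added over 20 h to 2 (3 equiv, 60 wt% in water)
Reagents that add atoms: none
Why: Direct proline-catalysed cross-aldol (enamine catalysis), in which the slowly added donor 1 forms the (E)-enamine and attacks the non-enolisable, more electrophilic aldehyde 2 through the hydrogen-bonded List–Houk chair transition state, setting the anti (2S,3R) pair that becomes C5 and C4 of the ring.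

Step 2
Reactants: 3 (2S,3R)-3-hydroxy-4,4-dimethoxy-2-(propan-2-yl)butanal
Product: 4 (2S,3R)-4,4-dimethoxy-2-(propan-2-yl)-3-[(triethylsilyl)oxy]butanal
Conditions: Et3SiCl, imidazole, CH2Cl2, 0 °C
Reagents that add atoms: chlorotriethylsilane CC[Si](Cl)(CC)CC
Why: O-Silylation that touches no stereocentre, giving a non-chelating triethylsilyl ether that stops retro-aldol and elimination of the beta-hydroxy aldehyde, leaves the next addition under open Felkin control, and is the more acid-labile of the two silyl groups used so it can be removed later while the other stays.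

Step 3
Reactants: 4 (2S,3R)-4,4-dimethoxy-2-(propan-2-yl)-3-[(triethylsilyl)oxy]butanal; 5 ethoxyethene
Product: 8 (3R,4R,5R)-3-[(tert-butyldimethylsilyl)oxy]-2-ethoxy-6,6-dimethoxy-4-(propan-2-yl)-5-[(triethylsilyl)oxy]hex-1-ene, via (1-ethoxyethenyl)lithium 6 (not isolated), via lithium alkoxide adduct 7 (not isolated)
Conditions: 5, t-BuLi, THF, −78 → 0 °C; then 4, −78 °C; then t-BuMe2SiOTf, −78 → −40 °C
Reagents that add atoms: tert-butyldimethylsilyl trifluoromethanesulfonate CC(C)(C)[Si](C)(C)OS(=O)(=O)C(F)(F)F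
Why: Felkin–Anh controlled addition of an acyl anion equivalent (1-alkoxyvinyllithium), in which the lithiated carbon of 6 becomes the ketone carbon C1 and attacks the aldehyde carbon C6 of 4 on the face where the 1,2 preference (C4 branch anti to the nucleophile) and the 1,3-anti preference of the non-chelating beta-silyloxy group reinforce each other in this anti aldehyde, giving the (3R) carbinol, which is silylated in the same flask so that O6 and O4 carry different silyl groups.

Step 4
Reactants: 8 (3R,4R,5R)-3-[(tert-butyldimethylsilyl)oxy]-2-ethoxy-6,6-dimethoxy-4-(propan-2-yl)-5-[(triethylsilyl)oxy]hex-1-ene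
Product: 11 (4S,5S,6R)-6-[(tert-butyldimethylsilyl)oxy]-4-hydroxy-5-(propan-2-yl)cyclohex-2-en-1-one, via cyclic mixed ketal 9 (not isolated), via methoxy ketone 10 (not isolated)
Conditions: Me3SiOTf (10 mol%), 2,6-di-tert-butyl-4-methylpyridine (20 mol%), CH2Cl2, −78 → −40 °C; then AcOH/THF/H2O (3:1:1), rt; then DBU, CH2Cl2, 0 °C → rt
Reagents that add atoms: water O
Why: Intramolecular Mukaiyama-type (Prins) addition of the enol ether carbon C2 to the oxocarbenium ion released from the dimethyl acetal closes the six-membered ring at C2–C3, mild aqueous acid then hydrolyses the ketal and the triethylsilyl ether while the tert-butyldimethylsilyl ether survives, and DBU expels methanol by E1cB to give the conjugated enone, so no new stereocentre persists and C4, C5 and C6 are untouched.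

Step 5
Reactants: 11 (4S,5S,6R)-6-[(tert-butyldimethylsilyl)oxy]-4-hydroxy-5-(propan-2-yl)cyclohex-2-en-1-one; 12 formaldehyde
Product: 13 (4S,5S,6R)-6-[(tert-butyldimethylsilyl)oxy]-4-hydroxy-2-(hydroxymethyl)-5-(propan-2-yl)cyclohex-2-en-1-one
Conditions: 12 (37 wt% in water, 3 equiv), 4-(dimethylamino)pyridine (0.5 equiv), THF/H2O, rt
Reagents that add atoms: none
Why: Morita–Baylis–Hillman hydroxymethylation, in which the pyridine catalyst adds reversibly to C3, the resulting enolate attacks formaldehyde at C2 and loss of the catalyst returns the enone carrying the C7 hydroxymethyl group, without creating a stereocentre or disturbing the silyl ether.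

Step 6
Reactants: 13 (4S,5S,6R)-6-[(tert-butyldimethylsilyl)oxy]-4-hydroxy-2-(hydroxymethyl)-5-(propan-2-yl)cyclohex-2-en-1-one; 14 (2E)-2-methylbut-2-enoyl chloride
Product: 16 [(3S,4R,5R)-5-hydroxy-3-{[(2E)-2-methylbut-2-enoyl]oxy}-6-oxo-4-(propan-2-yl)cyclohex-1-en-1-yl]methyl (2E)-2-methylbut-2-enoate, via bis-tiglate silyl ether 15 (not isolated)
Conditions: 14 (3 equiv), pyridine, 4-(dimethylamino)pyridine (10 mol%), CH2Cl2, 0 °C → rt; then HF·pyridine, THF, 0 °C → rt
Reagents that add atoms: none
Why: Nucleophile-catalysed esterification of the primary O7 and the allylic secondary O4 followed by fluoride-mediated desilylation in the same flask, where O6 stays masked during acylation, the tiglate double bonds keep their (E) geometry, and the trans-1,3 arrangement of O4 and O6 on the ring rules out acyl migration once O6 is free.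

**Compound list**
1 | 3-methylbutanal | CC(C)CC=O | starting material
2 | 2,2-dimethoxyacetaldehyde | COC(OC)C=O | starting material
3 | (2S,3R)-3-hydroxy-4,4-dimethoxy-2-(propan-2-yl)butanal | COC(OC)[C@H](O)[C@H](C(C)C)C=O | intermediate
4 | (2S,3R)-4,4-dimethoxy-2-(propan-2-yl)-3-[(triethylsilyl)oxy]butanal | COC(OC)[C@H](O[Si](CC)(CC)CC)[C@H](C(C)C)C=O | intermediate
5 | ethoxyethene (ethyl vinyl ether) | C=COCC | starting material
6 | (1-ethoxyethenyl)lithium | [Li]C(=C)OCC | intermediate
7 | lithium (3R,4R,5R)-2-ethoxy-6,6-dimethoxy-4-(propan-2-yl)-5-[(triethylsilyl)oxy]hex-1-en-3-olate | COC(OC)[C@H](O[Si](CC)(CC)CC)[C@H](C(C)C)[C@@H]([O-])C(=C)OCC.[Li+] | intermediate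
8 | (3R,4R,5R)-3-[(tert-butyldimethylsilyl)oxy]-2-ethoxy-6,6-dimethoxy-4-(propan-2-yl)-5-[(triethylsilyl)oxy]hex-1-ene | COC(OC)[C@H](O[Si](CC)(CC)CC)[C@H](C(C)C)[C@@H](O[Si](C)(C)C(C)(C)C)C(=C)OCC | intermediate
9 | (2R,3S,4R)-2-[(tert-butyldimethylsilyl)oxy]-1-ethoxy-1,5-dimethoxy-3-(propan-2-yl)-4-[(triethylsilyl)oxy]cyclohexane (both epimers at C1 and C5) | C1C(OC)[C@H](O[Si](CC)(CC)CC)[C@H](C(C)C)[C@@H](O[Si](C)(C)C(C)(C)C)C1(OC)OCC | intermediate
10 | (2R,3S,4R)-2-[(tert-butyldimethylsilyl)oxy]-4-hydroxy-5-methoxy-3-(propan-2-yl)cyclohexan-1-one (both epimers at C5) | C1C(OC)[C@H](O)[C@H](C(C)C)[C@@H](O[Si](C)(C)C(C)(C)C)C1=O | intermediate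
11 | (4S,5S,6R)-6-[(tert-butyldimethylsilyl)oxy]-4-hydroxy-5-(propan-2-yl)cyclohex-2-en-1-one | C1=C[C@H](O)[C@H](C(C)C)[C@@H](O[Si](C)(C)C(C)(C)C)C1=O | intermediate
12 | formaldehyde | C=O | starting material
13 | (4S,5S,6R)-6-[(tert-butyldimethylsilyl)oxy]-4-hydroxy-2-(hydroxymethyl)-5-(propan-2-yl)cyclohex-2-en-1-one | OCC1=C[C@H](O)[C@H](C(C)C)[C@@H](O[Si](C)(C)C(C)(C)C)C1=O | intermediate
14 | (2E)-2-methylbut-2-enoyl chloride (tigloyl chloride) | C/C=C(\C)C(Cl)=O | starting material
15 | [(3S,4S,5R)-5-[(tert-butyldimethylsilyl)oxy]-3-{[(2E)-2-methylbut-2-enoyl]oxy}-6-oxo-4-(propan-2-yl)cyclohex-1-en-1-yl]methyl (2E)-2-methylbut-2-enoate | C/C=C(\C)C(=O)OCC1=C[C@H](OC(=O)/C(C)=C/C)[C@H](C(C)C)[C@@H](O[Si](C)(C)C(C)(C)C)C1=O | intermediate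
16 | [(3S,4R,5R)-5-hydroxy-3-{[(2E)-2-methylbut-2-enoyl]oxy}-6-oxo-4-(propan-2-yl)cyclohex-1-en-1-yl]methyl (2E)-2-methylbut-2-enoate | C/C=C(\C)C(=O)OCC1=C[C@H](OC(=O)/C(C)=C/C)[C@H](C(C)C)[C@@H](O)C1=O | target

**Totals**
Total step count: 6. Longest linear sequence: 6 steps (1 or 2 to 16).

**Steps most likely to fail, with fallbacks**

Step 3 is at risk because a small vinyllithium may show only modest facial selectivity on an acyclic aldehyde. The fallback sets out from 4 and gives up kinetic control at C6, fixing it after the ring exists. The addition is run as before and the unwanted epimer, (3S,4R,5R)-3-[(tert-butyldimethylsilyl)oxy]-2-ethoxy-6,6-dimethoxy-4-(propan-2-yl)-5-[(triethylsilyl)oxy]hex-1-ene F1, is not separated. Under the conditions of step 4 it passes through its cyclic mixed ketal, (2S,3S,4R)-2-[(tert-butyldimethylsilyl)oxy]-1-ethoxy-1,5-dimethoxy-3-(propan-2-yl)-4-[(triethylsilyl)oxy]cyclohexane F2, and its methoxy ketone, (2S,3S,4R)-2-[(tert-butyldimethylsilyl)oxy]-4-hydroxy-5-methoxy-3-(propan-2-yl)cyclohexan-1-one F3, to the 6-epimeric enone, (4S,5S,6S)-6-[(tert-butyldimethylsilyl)oxy]-4-hydroxy-5-(propan-2-yl)cyclohex-2-en-1-one F4. F4 is then epimerised at the carbon next to the ketone (DBU, toluene, 40 °C). The equilibrium should favour 11, whose silyloxy group is equatorial and trans to the equatorial isopropyl group, whereas F4 must place O4 and O6 syn-diaxial or the isopropyl group axial. The fallback comes back to the route at 11.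

Step 4 is at risk because the Lewis-acid ring closure needs the acetal to ionise cleanly next to a silyloxy group without the enol ether being lost first. The fallback sets out from 8 and closes the ring by aldol condensation of the free dicarbonyl compound instead. Aqueous CF3CO2H in CH2Cl2 at 0 °C hydrolyses the enol ether, the acetal and the triethylsilyl ether to the keto-aldehyde, (2R,3S,4R)-4-[(tert-butyldimethylsilyl)oxy]-2-hydroxy-5-oxo-3-(propan-2-yl)hexanal F5. Pyrrolidinium acetate in CH2Cl2 at rt then gives, by intramolecular enamine aldol addition of the methyl ketone to the aldehyde, the ketol, (2R,3S,4R)-2-[(tert-butyldimethylsilyl)oxy]-4,5-dihydroxy-3-(propan-2-yl)cyclohexan-1-one F6, which loses water in the same flask. The fallback comes back to the route at 11.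

Step 5 is at risk because the enone is hindered and oxygenated at the gamma position, which slows conjugate addition of the amine catalyst. The fallback sets out from 11 and replaces the organocatalytic C–C bond formation by halogenation and cross-coupling. I2 and pyridine in CH2Cl2 give the iodoenone, (4R,5S,6R)-6-[(tert-butyldimethylsilyl)oxy]-4-hydroxy-2-iodo-5-(propan-2-yl)cyclohex-2-en-1-one F7. Stille coupling of F7 with Bu3SnCH2OH (Pd(PPh3)4, CuI, DMF, 60 °C) installs the hydroxymethyl group, and the fallback comes back to the route at 13.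

**Further compounds**
F1 | step 3 | (3S,4R,5R)-3-[(tert-butyldimethylsilyl)oxy]-2-ethoxy-6,6-dimethoxy-4-(propan-2-yl)-5-[(triethylsilyl)oxy]hex-1-ene | COC(OC)[C@H](O[Si](CC)(CC)CC)[C@H](C(C)C)[C@H](O[Si](C)(C)C(C)(C)C)C(=C)OCC
F2 | step 3 | (2S,3S,4R)-2-[(tert-butyldimethylsilyl)oxy]-1-ethoxy-1,5-dimethoxy-3-(propan-2-yl)-4-[(triethylsilyl)oxy]cyclohexane | C1C(OC)[C@H](O[Si](CC)(CC)CC)[C@H](C(C)C)[C@H](O[Si](C)(C)C(C)(C)C)C1(OC)OCC
F3 | step 3 | (2S,3S,4R)-2-[(tert-butyldimethylsilyl)oxy]-4-hydroxy-5-methoxy-3-(propan-2-yl)cyclohexan-1-one | C1C(OC)[C@H](O)[C@H](C(C)C)[C@H](O[Si](C)(C)C(C)(C)C)C1=O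
F4 | step 3 | (4S,5S,6S)-6-[(tert-butyldimethylsilyl)oxy]-4-hydroxy-5-(propan-2-yl)cyclohex-2-en-1-one | C1=C[C@H](O)[C@H](C(C)C)[C@H](O[Si](C)(C)C(C)(C)C)C1=O
F5 | step 4 | (2R,3S,4R)-4-[(tert-butyldimethylsilyl)oxy]-2-hydroxy-5-oxo-3-(propan-2-yl)hexanal | O=C[C@H](O)[C@H](C(C)C)[C@@H](O[Si](C)(C)C(C)(C)C)C(C)=O
F6 | step 4 | (2R,3S,4R)-2-[(tert-butyldimethylsilyl)oxy]-4,5-dihydroxy-3-(propan-2-yl)cyclohexan-1-one | C1C(O)[C@H](O)[C@H](C(C)C)[C@@H](O[Si](C)(C)C(C)(C)C)C1=O
F7 | step 5 | (4R,5S,6R)-6-[(tert-butyldimethylsilyl)oxy]-4-hydroxy-2-iodo-5-(propan-2-yl)cyclohex-2-en-1-one | IC1=C[C@H](O)[C@H](C(C)C)[C@@H](O[Si](C)(C)C(C)(C)C)C1=O
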